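## Retrosynthetic overview

1. Target 12 comes from tetralin-2,3-dicarboxylate 10 (LiAlH4, then desilylation); the two carboxyls of 10 are tied to a C2-symmetric trans-cyclohexane-1,2-diol.
2. The tetralin ring of 10 comes from ring expansion (4 to 6) of the all-trans 3,4-diarylcyclobutane-1,2-dicarboxylate 9: the diaryl C–C bond breaks and one benzylic carbon re-bonds to the ortho carbon of the other arene (sets C1).
3. Cyclobutane 9 comes from a tether-controlled intramolecular [2+2] photocycloaddition of bis-cinnamate 8 (forms the C2–C3 bond, sets C2 and C3).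
4. 8 comes from a double Heck coupling of aryl bromide 4 with diacrylate 7; 4 from catechol (methylation, bromination, silylation); 7 from the diol and acryloyl chloride.
5. Ring order: arenes (from catechol), then cyclobutane with its eight-membered dilactone, then the tetralin carbocycle.

Assumption: the SMILES is read as (1R,2S,3S)-isolariciresinol, the (−)-enantiomer; the sense of induction by the diol tether in step 6 is not assigned in advance and is left to experiment.

## Route

Step 1
Reactants: 1 catechol
Product: 2 guaiacol (2-methoxyphenol)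
Conditions: MeI (1.0 equiv), K2CO3 (1.0 equiv), acetone, reflux (1 in 1.5-fold excess, recovered)
Reagents that add atoms: methyl iodide, CI
Why: Williamson O-methylation of the mono-phenoxide; one equivalent of base and excess 1 keep dimethylation low, and no stereocentre is involved.

Step 2
Reactants: 2 guaiacol
Product: 3 4-bromo-2-methoxyphenol
Conditions: NBS (1.0 equiv), MeCN, 0 °C to rt
Reagents that add atoms: N-bromosuccinimide, O=C1CCC(=O)N1Br
Why: Electrophilic aromatic bromination in which the free OH is the stronger director, so bromine enters para to OH.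

Step 3
Reactants: 3 4-bromo-2-methoxyphenol
Product: 4 (4-bromo-2-methoxyphenoxy)(tert-butyl)dimethylsilane
Conditions: TBSCl, imidazole, DMF, rt
Reagents that add atoms: tert-butyldimethylsilyl chloride, CC(C)(C)[Si](C)(C)Cl
Why: Standard silyl ether protection of the phenol; it keeps a π-donating oxygen para to the future benzylic carbon (needed in step 7) and is cleaved by hydroxide in step 8.

Step 4
Reactants: 5 trans-cyclohexane-1,2-diol (enantiomer chosen for the configuration of 9); 6 acryloyl chloride
Product: 7 trans-cyclohexane-1,2-diyl diacrylate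
Conditions: 6 (2.3 equiv), Et3N, CH2Cl2, 0 °C to rt
Reagents that add atoms: none
Why: Acylation of both secondary hydroxyls by the acid chloride (esterification); the carbinol stereocentres are not touched.

Step 5
Reactants: 4 (4-bromo-2-methoxyphenoxy)(tert-butyl)dimethylsilane; 7 trans-cyclohexane-1,2-diyl diacrylate
Product: 8 trans-cyclohexane-1,2-diyl bis{(E)-3-[4-(tert-butyldimethylsilyloxy)-3-methoxyphenyl]acrylate}
Conditions: 4 (2.3 equiv), Pd(OAc)2 (5 mol %), P(o-tol)3 (12 mol %), Et3N, DMF, 100 °C
Reagents that add atoms: none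
Why: Double Mizoroki–Heck arylation of the two terminal acrylate C=C bonds; syn insertion and syn β-hydride elimination give the (E)-cinnamates.

Step 6
Reactants: 8 tethered bis-cinnamate
Product: 9 (1S,2S,3R,4R)-3,4-bis[4-(tert-butyldimethylsilyloxy)-3-methoxyphenyl]cyclobutane-1,2-dicarboxylic acid cyclic diester of trans-cyclohexane-1,2-diol (all four cyclobutane substituents mutually trans, δ-truxinate type)
Conditions: thioxanthen-9-one (10 mol %), degassed MeCN (3 mM), 405 nm LEDs, rt
Reagents that add atoms: none
Why: Intramolecular triplet-sensitised [2+2] photocycloaddition: the two ester-bearing carbons bond first to give a bis-benzylic 1,4-diradical that closes to the all-trans cyclobutane, and the diequatorial trans-diol (O–C–C–O about 60°), used as whichever enantiomer delivers 9, is proposed to admit into the eight-membered dilactone only the diradical whose new centres are both S (carboxyl–C–C–carboxyl twist imposed by the tether), so the future C2 and C3 are set here in absolute terms and the two aryl-bearing centres are set trans.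

Step 7
Reactants: 9 tethered all-trans cyclobutane
Product: 10 (1R,2S,3S)-7-(tert-butyldimethylsilyloxy)-1-[4-(tert-butyldimethylsilyloxy)-3-methoxyphenyl]-6-methoxy-1,2,3,4-tetrahydronaphthalene-2,3-dicarboxylic acid cyclic diester of trans-cyclohexane-1,2-diol
Conditions: 9-mesityl-3,6-di-tert-butyl-10-phenylacridinium tetrafluoroborate (5 mol %), PhSSPh (10 mol %), (CF3)2CHOH/ClCH2CH2Cl 1:4 (0.02 M), 450 nm LEDs, rt, argon
Reagents that add atoms: none
Why: Proposed new method: photo-oxidation of one dialkoxyarene gives an arene radical cation whose strained, doubly benzylic cyclobutane bond (between the two aryl-bearing carbons) cleaves to a distonic 1,4-radical cation; the p-silyloxybenzyl cation end is then captured by the ortho carbon (para to OMe) of the other arene in a six-ring Friedel–Crafts closure with the aryl pseudo-equatorial (C1 trans to C2), proton loss re-aromatises, and the remaining benzylic radical takes a hydrogen atom from thiophenol while the thiyl radical re-oxidises the reduced acridine, giving a redox-neutral, non-pericyclic 4-to-6 ring expansion; cycloreversion is disfavoured because it would give an electron-poor cinnamate radical cation, and relief of the strained trans-fused dilactone (twist about +116° in 9, about +56° in 10) adds driving force; the closest known reactions are the radical-cation vinylcyclobutane-to-cyclohexene rearrangement, formation of 1-aryltetralins from 1,4-radical cations of arylalkene dimers, and acridinium/thiol anti-Markovnikov hydrofunctionalisation, none shown on truxinate-type cyclobutanes.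

Step 8
Reactants: 10 tethered tetralin diester
Product: 12 (−)-isolariciresinol, via bis-TBS isolariciresinol 11 (not isolated)
Conditions: LiAlH4 (2.5 equiv), THF, 0 °C to rt; then MeOH, 2 M aq NaOH, rt; 1 M HCl to pH 6
Reagents that add atoms: none
Why: Hydride reduction of both ester carbonyls gives the two CH2OH groups and releases the diol tether without touching C1, C2 or C3, and the aryl silyl ethers are then cleaved by methanolic hydroxide in the same flask (ester reduction, then base-mediated desilylation).

## Compound list

1 | catechol (benzene-1,2-diol) | Oc1ccccc1O | starting material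
2 | guaiacol (2-methoxyphenol) | COc1ccccc1O | intermediate
3 | 4-bromo-2-methoxyphenol | COc1cc(Br)ccc1O | intermediate
4 | (4-bromo-2-methoxyphenoxy)(tert-butyl)dimethylsilane | COc1cc(Br)ccc1O[Si](C)(C)C(C)(C)C | intermediate
5 | trans-cyclohexane-1,2-diol (chiral tether, one enantiomer, recovered in step 8; drawn without its configuration here and in 7–10 and F1–F4) | OC1CCCCC1O | starting material
6 | acryloyl chloride | C=CC(Cl)=O | starting material
7 | trans-cyclohexane-1,2-diyl diacrylate | C=CC(=O)OC1CCCCC1OC(=O)C=C | intermediate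
8 | trans-cyclohexane-1,2-diyl bis{(E)-3-[4-(tert-butyldimethylsilyloxy)-3-methoxyphenyl]acrylate} | COc1cc(/C=C/C(=O)OC2CCCCC2OC(=O)/C=C/c2ccc(O[Si](C)(C)C(C)(C)C)c(OC)c2)ccc1O[Si](C)(C)C(C)(C)C | intermediate
9 | (1S,2S,3R,4R)-3,4-bis[4-(tert-butyldimethylsilyloxy)-3-methoxyphenyl]cyclobutane-1,2-dicarboxylic acid cyclic diester of trans-cyclohexane-1,2-diol (all-trans cyclobutane) | COc1cc(ccc1O[Si](C)(C)C(C)(C)C)[C@H]1[C@H](C(=O)OC3CCCCC3OC2=O)[C@@H]2[C@@H]1c1ccc(O[Si](C)(C)C(C)(C)C)c(OC)c1 | intermediate
10 | (1R,2S,3S)-7-(tert-butyldimethylsilyloxy)-1-[4-(tert-butyldimethylsilyloxy)-3-methoxyphenyl]-6-methoxy-1,2,3,4-tetrahydronaphthalene-2,3-dicarboxylic acid cyclic diester of trans-cyclohexane-1,2-diol | COc1cc([C@@H]2c3cc(O[Si](C)(C)C(C)(C)C)c(OC)cc3C[C@H](C(=O)OC4CCCCC4OC5=O)[C@H]25)ccc1O[Si](C)(C)C(C)(C)C | intermediate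
11 | bis-TBS isolariciresinol: [(1R,2S,3S)-7-(tert-butyldimethylsilyloxy)-1-[4-(tert-butyldimethylsilyloxy)-3-methoxyphenyl]-6-methoxy-1,2,3,4-tetrahydronaphthalene-2,3-diyl]dimethanol | COc1cc([C@@H]2c3cc(O[Si](C)(C)C(C)(C)C)c(OC)cc3C[C@H](CO)[C@H]2CO)ccc1O[Si](C)(C)C(C)(C)C | intermediate
12 | (−)-isolariciresinol: [(1R,2S,3S)-7-hydroxy-1-(4-hydroxy-3-methoxyphenyl)-6-methoxy-1,2,3,4-tetrahydronaphthalene-2,3-diyl]dimethanol | COc1cc([C@@H]2c3cc(O)c(OC)cc3C[C@H](CO)[C@H]2CO)ccc1O | target

## Step count and risks

Total steps: 8. Longest linear sequence: 7 (steps 1, 2, 3, 5, 6, 7, 8; step 4 is a one-step side branch).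

Most likely to fail:

**Step 7 (the proposed ring expansion).** Risks are cycloreversion of the radical cation to 8, proton loss from the benzylic cation to an alkene, and over-oxidation of 10. The fallback uses known chemistry only, sets out from 8 and comes back at 12. Hydrogenation of 8 (H2, Pd/C, EtOAc) gives the tethered bis(3-arylpropanoate) F1. Its bis(lithium enolate) (LiN(iPr)2, THF, −78 °C) is oxidised with CuCl2 in a tether-templated oxidative enolate coupling (with the diol enantiomer that leads to the 2S,3S series) to the tethered (2S,3S)-2,3-dibenzylsuccinate F2, the matched diequatorial isomer on the same tether model. Bu4NF removes the silyl groups to give the bis-phenol F3. DDQ in CH2Cl2/CF3CO2H at 0 °C abstracts hydride from one 4-hydroxybenzylic CH2 (the two are equivalent), and the p-hydroxybenzyl cation closes onto the other ring para to OMe, the oxidative Friedel–Crafts cyclisation used for phenolic dibenzyl lignans, giving the tetralin diester bis-phenol F4 with C1 trans to C2. LiAlH4 in THF then reduces F4 to 12.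

**Step 6 (tether-controlled [2+2]).** Risks are low diastereoselection, cis-fused isomers, and strain in the eight-membered dilactone. The fallback replaces asymmetric induction by resolution, sets out from 4 and comes back at 11. Heck coupling of 4 with methyl acrylate (C=CC(=O)OC) gives the methyl cinnamate F5. Sensitised intermolecular dimerisation (thioxanthen-9-one, 405 nm, 0.5 M, flow) gives the racemic all-trans dimer, which is separated from minor isomers and resolved on a chiral stationary phase into the (1S,2S,3R,4R)-dimethyl diester F6 (kept) and its (1R,2R,3S,4S)-enantiomer F7 (set aside). F6 under the conditions of step 7 gives the tetralin dimethyl diester F8, and LiAlH4 reduces F8 to 11, which is desilylated as in step 8.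

**Step 5 (double Heck).** Risks are incomplete second coupling on an electron-rich aryl bromide and radical polymerisation of the diacrylate at 100 °C. The fallback forms the C–C bond on a simple acrylate first and the two C–O bonds last; it sets out from 4 and comes back at 8. A single Heck coupling of 4 with acrylic acid (C=CC(=O)O; Pd(OAc)2, P(o-tol)3, Et3N, DMF) gives the cinnamic acid F9. Carbodiimide esterification of diol 5 with two equivalents of F9 (EDC, DMAP, CH2Cl2) then gives 8 without passing through 7.

## Further compounds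

F1 | step 7 | trans-cyclohexane-1,2-diyl bis{3-[4-(tert-butyldimethylsilyloxy)-3-methoxyphenyl]propanoate} | COc1cc(CCC(=O)OC2CCCCC2OC(=O)CCc2ccc(O[Si](C)(C)C(C)(C)C)c(OC)c2)ccc1O[Si](C)(C)C(C)(C)C
F2 | step 7 | (2S,3S)-2,3-bis[4-(tert-butyldimethylsilyloxy)-3-methoxybenzyl]succinic acid cyclic diester of trans-cyclohexane-1,2-diol | COc1cc(C[C@H](C(=O)OC3CCCCC3OC2=O)[C@@H]2Cc4ccc(O[Si](C)(C)C(C)(C)C)c(OC)c4)ccc1O[Si](C)(C)C(C)(C)C
F3 | step 7 | (2S,3S)-2,3-bis(4-hydroxy-3-methoxybenzyl)succinic acid cyclic diester of trans-cyclohexane-1,2-diol | COc1cc(C[C@H](C(=O)OC3CCCCC3OC2=O)[C@@H]2Cc4ccc(O)c(OC)c4)ccc1O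
F4 | step 7 | (1R,2S,3S)-7-hydroxy-1-(4-hydroxy-3-methoxyphenyl)-6-methoxy-1,2,3,4-tetrahydronaphthalene-2,3-dicarboxylic acid cyclic diester of trans-cyclohexane-1,2-diol | COc1cc([C@@H]2c3cc(O)c(OC)cc3C[C@H](C(=O)OC4CCCCC4OC5=O)[C@H]25)ccc1O
F5 | step 6 | methyl (E)-3-[4-(tert-butyldimethylsilyloxy)-3-methoxyphenyl]acrylate | COC(=O)/C=C/c1ccc(O[Si](C)(C)C(C)(C)C)c(OC)c1
F6 | step 6 | dimethyl (1S,2S,3R,4R)-3,4-bis[4-(tert-butyldimethylsilyloxy)-3-methoxyphenyl]cyclobutane-1,2-dicarboxylate | COc1cc(ccc1O[Si](C)(C)C(C)(C)C)[C@H]1[C@H](C(=O)OC)[C@@H](C(=O)OC)[C@@H]1c1ccc(O[Si](C)(C)C(C)(C)C)c(OC)c1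
F7 | step 6 | dimethyl (1R,2R,3S,4S)-3,4-bis[4-(tert-butyldimethylsilyloxy)-3-methoxyphenyl]cyclobutane-1,2-dicarboxylate (enantiomer set aside) | COc1cc(ccc1O[Si](C)(C)C(C)(C)C)[C@@H]1[C@@H](C(=O)OC)[C@H](C(=O)OC)[C@H]1c1ccc(O[Si](C)(C)C(C)(C)C)c(OC)c1
F8 | step 6 | dimethyl (1R,2S,3S)-7-(tert-butyldimethylsilyloxy)-1-[4-(tert-butyldimethylsilyloxy)-3-methoxyphenyl]-6-methoxy-1,2,3,4-tetrahydronaphthalene-2,3-dicarboxylate | COc1cc([C@@H]2c3cc(O[Si](C)(C)C(C)(C)C)c(OC)cc3C[C@H](C(=O)OC)[C@H]2C(=O)OC)ccc1O[Si](C)(C)C(C)(C)C
F9 | step 5 | (E)-3-[4-(tert-butyldimethylsilyloxy)-3-methoxyphenyl]acrylic acid | COc1cc(/C=C/C(=O)O)ccc1O[Si](C)(C)C(C)(C)C
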